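The time of reading came first for me: each flask was to be read at 4.0 min, so I wanted to know whether anything would still be moving by then.

| setting | Thursday's | Monday's | Tuesday's |
|---|---|---|---|
| substrate | 0.50 mM | 0.50 mM | 0.50 mM |
| coupling partner | 0.350 mM | 0.350 mM | 0.350 mM |
| temperature | 20 °C | 50 °C | 80 °C |
| time | 4.0 min | 4.0 min | 4.0 min |

    substrate + coupling partner → product (k1 = 300 /M/s, Ea1 = 45.0 kJ/mol)
    (constants at 20 °C)

- the constants hold at 20 °C; other temperatures follow from the activation energies

- the flask that comes out highest in amount of product, in percent of the substrate charged, or "all alike" when all lie within 1.5 percentage points (Thursday's / Monday's / Tuesday's / all alike)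
- product at the end, in percent of the substrate charged, Thursday's
- product at the end, in percent of the substrate charged, Monday's
- product at the end, in percent of the substrate charged, Tuesday's

I reckoned the end state before the rate. Substrate and coupling partner react one for one, and [coupling partner] starts at 0.350 mM against 0.50 mM of substrate, so coupling partner is the limiting reagent and product can reach 70.0 % of the substrate charged; that share, the smaller charge divided by the substrate charge, I called the ceiling. For the rate I looked at what [substrate] does in the course of a run. Late in a run [substrate] approaches the excess, 0.150 mM, so coupling partner then decays pseudo-first-order, with a time constant equal to the inverse of the rate constant times that concentration. On the lowest rung of my ladder stood Tuesday's, with 0.965 s, shorter than Thursday's by the factor 23. Monday's, at 50 °C, stood on the rung above it, and Thursday's above that, with 22.2 s. The top rung was the run itself, 10.8 of Thursday's time constants long, so I committed to the ceiling in each flask at the reading.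

The forecast gave 70 %, 70 % and 70 % for Thursday's, Monday's and Tuesday's, hence all alike, holding that “all three flasks reach that ceiling”. Its timescale at 20 °C was about 10 seconds where my late-run time constant for Thursday's was 22.2 s, but its three numbers were the same as the ceiling I had committed to.

The simulation gave 70.0 %, 70.0 % and 70.0 %, hence all alike. Tuesday's reading matched the ceiling of 70.0 %, and the reading at 40.0 min was still 70.0 %. I then took Tuesday's flask with [substrate] raised to 2.0 mM: the same ceiling, the smaller charge over the substrate charge, came to 17.5 %, and that flask gave 17.5 % of product at 4.00 min, with 82.5 % of the substrate charged still there.

The constants belong to no real substance; the result is computed.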